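(The data were generated by integration with made-up constants.)

Ash looks nearly like Thursday's run, with the same X and 0.600 M of E against 0.51 M, but it runs to 12 h, whereas Thursday's last reading came at 8.00 h.

| setting | Thursday's | Saturday's | ash | cedar |
|---|---|---|---|---|
| X | 0.20 M | 0.20 M | 0.20 M | 0.20 M |
| E | 0.51 M | 0.81 M | 0.600 M | 1.20 M |
| remark | run made earlier | run made earlier |  |  |
| time |  |  | 12 h | 12 h |
| volume of the second phase over the first |  |  | 1.0 | 1.0 |

| run | time / h | Q / % | X / % |
|---|---|---|---|
| Thursday's | 0.667 | 0.9 | 99.1 |
| Thursday's | 1.33 | 3.4 | 96.7 |
| Thursday's | 2.50 | 8.6 | 91.2 |
| Thursday's | 4.00 | 16.3 | 83.6 |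
| Thursday's | 8.00 | 29.6 | 70.8 |
| Saturday's | 0.667 | 2.0 | 98.3 |
| Saturday's | 1.33 | 5.6 | 94.3 |
| Saturday's | 2.50 | 13.8 | 86.6 |
| Saturday's | 4.00 | 24.4 | 75.2 |
| Saturday's | 8.00 | 40.8 | 59.1 |

(readings scatter by 0.3 percentage points)

- in the second phase: E; everything else is in the first
- charges count per volume of the first phase; a concentration in a rate is the amount of a species over the volume of its own phase; every rate counts per litre of the first phase
- what was read earlier has a scatter of 0.3 percentage points, one standard deviation
- the earlier runs hold the two phases in the same ratio of volumes as the flask asked about

- which of these there is most of at the end, counted by the X in it, ash (X / Q)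
- which of these there is most of at the end, counted by the X in it, cedar (X / Q)
- how much there is at the end of the one of these that leads, in percent of the X charged: ash
- how much there is at the end of the one of these that leads, in percent of the X charged: cedar

E has to cross into the first phase before it meets X. I took the joining with X to be quick and in balance once E has crossed (a pre-equilibrium). Then Q over X follows the reagent that has crossed, and at a given time that amount should scale with the E charged. So I read Q over X divided by the molarity of E charged, which I call the binding ratio 0.820 /M, here as Thursday's run gave it at 8.00 h. Saturday's run, with 0.81 M of E, read 0.852 /M at that time, so the two readings differed by a factor of 1.04 while the E charged differed by a factor of 1.59.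

X and Q stand level when the binding ratio equals one over the E charged, which is 1.67 /M for ash and 0.833 /M for cedar. Thursday's run read 0.382 /M at 4.00 h. My own straight extension over the further 4.00 h gave 1.26 /M at 12 h. Thursday's run stood with Q over X at 0.418 at its last reading. By this line ash, with more E and more time, was to stand at 0.756, still below one, so I expected X to lead ash at 56.9%. Cedar's crossing lay about where the runs already stood at 8.00 h, so I expected Q to lead cedar at 60.1%.

The forecast, which read that “the rate is first order in E”, gave X leading ash at 61% and Q leading cedar at 62%.

The flask gave X leading ash at 61.2% and Q leading cedar at 57.9%.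

    X + Z ⇌ Q (K = 2.54 /M, k = 0.826 /M/h)
    Z ⇌ E, rate k2*([Z] - [E]/K2) per volume of the first phase (partition coefficient = 0.732, kL = 0.0915 /h)

At 12 h the binding ratio came to 1.06 /M in ash, below its crossing, and 1.15 /M in cedar, above its crossing and below my line. Thursday's binding ratio, applied to ash stopped at 8.0 h, gave X at 67.0%, and that flask held 66.9%. In ash at the end, the joining of X and Z, taken by itself with both directions together, had a relaxation half-life of 1.07 h, far shorter than the 12 h of the run.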